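The target is a 3',8-linked biflavone: C3' of ring B of the 5-hydroxy-7-methoxy-6-methylflavone unit is bonded to C8 of ring A of the apigenin unit. Everything rests on cutting this one biaryl bond. The key step, a Suzuki–Miyaura coupling of two complete O-protected flavones, assembles the whole carbon skeleton in one operation. It exploits two features: C8 sits between O1 and the C7 oxygen of ring A, where electrophilic iodination of a 5,7-dialkoxyflavone lands, and C3' is ortho to the C4' oxygen of ring B, so a 3-bromo-4-benzyloxybenzaldehyde brings the boron site in. Precursors: 8-iodo-tri-O-benzylapigenin and the 3'-pinacolboronate of the 4'-O-benzyl-5,7-di-O-methyl-6-methylflavone.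

Key step: step 8

Assumption: the biaryl axis is treated as stereochemically undefined, since the target structure carries no axial descriptor. 2,6-Dimethoxytoluene, 4-(benzyloxy)-3-bromobenzaldehyde and apigenin are taken as purchasable.

Step 1
Reactants: 1 2,6-dimethoxytoluene
Product: 3 3,5-dimethoxy-4-methylphenol, via arylboronate 2 (not isolated)
Conditions: [Ir(OMe)(cod)]2 (1.5 mol%), 4,4'-di-tert-butyl-2,2'-bipyridine (3 mol%), B2pin2 (0.6 equiv), THF, 80 °C; then KHSO5 (as Oxone, 2KHSO5·KHSO4·K2SO4), acetone/H2O, rt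
Reagents that add atoms: potassium peroxymonosulfate, [K+].OOS(=O)(=O)[O-] (phenol oxygen); bis(pinacolato)diboron, CC1(C)OB(OC1(C)C)B1OC(C)(C)C(C)(C)O1 (boryl group of intermediate 2 only)
Why: Sterically governed iridium-catalysed C–H borylation should go to the only ring C–H without an ortho substituent (C4, para to the methyl group), and peroxymonosulfate oxidation of the C–B bond then gives the phenol (one-pot C–H borylation/oxidation).

Step 2
Reactants: 3 3,5-dimethoxy-4-methylphenol
Product: 4 1-(6-hydroxy-2,4-dimethoxy-3-methylphenyl)ethan-1-one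
Conditions: Ac2O, BF3·OEt2, 90 °C; then H2O
Reagents that add atoms: acetic anhydride, CC(=O)OC(C)=O
Why: Friedel–Crafts C-acetylation ortho to the phenol; the two free ring positions are equivalent, so a single ketone should form whose free chelated OH is flanked by ring C–H while the methyl-flanked oxygen stays methylated, which fixes the later 6-methyl (not 8-methyl) pattern.

Step 3
Reactants: 4 1-(6-hydroxy-2,4-dimethoxy-3-methylphenyl)ethan-1-one; 5 4-(benzyloxy)-3-bromobenzaldehyde
Product: 6 (E)-3-[4-(benzyloxy)-3-bromophenyl]-1-(6-hydroxy-2,4-dimethoxy-3-methylphenyl)prop-2-en-1-one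
Conditions: KOH, EtOH/H2O, rt
Reagents that add atoms: none
Why: Claisen–Schmidt condensation of a methyl ketone with a non-enolisable aldehyde; dehydration of the aldol should give the thermodynamically favoured E-enone.

Step 4
Reactants: 6 (E)-3-[4-(benzyloxy)-3-bromophenyl]-1-(6-hydroxy-2,4-dimethoxy-3-methylphenyl)prop-2-en-1-one
Product: 7 2-[4-(benzyloxy)-3-bromophenyl]-5,7-dimethoxy-6-methyl-4H-chromen-4-one
Conditions: I2 (10 mol%), DMSO, 130 °C
Reagents that add atoms: none
Why: Iodine-catalysed oxidative cyclisation of a 2'-hydroxychalcone (oxa-Michael addition of the single free phenol, 6-endo-trig, then iodination and loss of HI, with DMSO re-oxidising HI); because the methyl-flanked oxygen is blocked as its methyl ether, only the 6-methyl flavone can form.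

Step 5
Reactants: 7 2-[4-(benzyloxy)-3-bromophenyl]-5,7-dimethoxy-6-methyl-4H-chromen-4-one
Product: 8 2-[4-(benzyloxy)-3-(4,4,5,5-tetramethyl-1,3,2-dioxaborolan-2-yl)phenyl]-5,7-dimethoxy-6-methyl-4H-chromen-4-one
Conditions: PdCl2(dppf) (5 mol%), B2pin2, KOAc, 1,4-dioxane, 90 °C
Reagents that add atoms: bis(pinacolato)diboron, CC1(C)OB(OC1(C)C)B1OC(C)(C)C(C)(C)O1
Why: Miyaura borylation of the aryl bromide; the weak base KOAc should suppress homocoupling, and the chromone and the benzyl ether are inert.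

Step 6
Reactants: 9 apigenin (5,7-dihydroxy-2-(4-hydroxyphenyl)-4H-chromen-4-one)
Product: 10 5,7-bis(benzyloxy)-2-[4-(benzyloxy)phenyl]-4H-chromen-4-one
Conditions: BnBr (4.5 equiv), K2CO3, DMF, 80 °C
Reagents that add atoms: benzyl bromide, BrCc1ccccc1
Why: Williamson ether synthesis; excess halide and heating are used so that the hydrogen-bonded 5-OH is alkylated as well as the 7- and 4'-OH groups.

Step 7
Reactants: 10 5,7-bis(benzyloxy)-2-[4-(benzyloxy)phenyl]-4H-chromen-4-one
Product: 11 5,7-bis(benzyloxy)-2-[4-(benzyloxy)phenyl]-8-iodo-4H-chromen-4-one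
Conditions: N-iodosuccinimide (1.05 equiv), CF3CO2H (0.3 equiv), MeCN/CH2Cl2, 0 °C to rt
Reagents that add atoms: N-iodosuccinimide, O=C1CCC(=O)N1I
Why: Electrophilic aromatic iodination; the trioxygenated ring A is far more reactive than ring B or the benzyl rings, and in 5,7-dialkoxyflavones attack is expected at C8 (between O1 and the C7 oxygen, para to the C5 oxygen) and not at C6, which is shielded by two benzyloxy groups.

Step 8
Reactants: 11 5,7-bis(benzyloxy)-2-[4-(benzyloxy)phenyl]-8-iodo-4H-chromen-4-one; 8 2-[4-(benzyloxy)-3-(4,4,5,5-tetramethyl-1,3,2-dioxaborolan-2-yl)phenyl]-5,7-dimethoxy-6-methyl-4H-chromen-4-one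
Product: 12 5,7-bis(benzyloxy)-8-[2-(benzyloxy)-5-(5,7-dimethoxy-6-methyl-4-oxo-4H-chromen-2-yl)phenyl]-2-[4-(benzyloxy)phenyl]-4H-chromen-4-one
Conditions: Pd(OAc)2 (5 mol%), SPhos (10 mol%), K3PO4 (3 equiv), toluene/H2O (10:1), 100 °C
Reagents that add atoms: none
Why: Suzuki–Miyaura cross-coupling: zerovalent palladium formed from Pd(OAc)2 and SPhos inserts into the C8–I bond of 11, the base-activated boronate 8 transfers its C3' aryl group, and reductive elimination forms the C3'–C8 biaryl bond. The closest known reaction type is the Suzuki coupling of 8-iodo-5,7-dialkoxyflavones with flavone 3'-boronates used for 3',8-linked biflavones. No ring is closed and no stereocentre is formed; the new axis carries three ortho substituents and is not a defined stereoelement of the target. The step needs site fidelity at both carbons, which is secured because each partner carries exactly one reactive bond (the bromide was consumed in step 5 and iodine sits only at C8), and chemoselectivity, which is secured because every phenol is an ether and the chromone carbonyls tolerate the mild base. The bulky, electron-rich biarylphosphine should speed oxidative addition to the electron-rich, doubly ortho-oxygenated iodide and reductive elimination to the hindered biaryl. Boron is placed on the less hindered partner because a 2,6-dioxygenated arylboron would be prone to protodeboronation.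

Step 9
Reactants: 12 5,7-bis(benzyloxy)-8-[2-(benzyloxy)-5-(5,7-dimethoxy-6-methyl-4-oxo-4H-chromen-2-yl)phenyl]-2-[4-(benzyloxy)phenyl]-4H-chromen-4-one
Product: 13 5,7-dihydroxy-8-[2-hydroxy-5-(5-hydroxy-7-methoxy-6-methyl-4-oxo-4H-chromen-2-yl)phenyl]-2-(4-hydroxyphenyl)-4H-chromen-4-one (target)
Conditions: BCl3 (excess), pentamethylbenzene, CH2Cl2, −78 °C to 0 °C; then H2O
Reagents that add atoms: none
Why: Lewis acid ether cleavage: BCl3 should remove the four benzyl ethers (pentamethylbenzene traps the benzyl cations and prevents C-benzylation) and cleave the 5-O-methyl ether through its six-membered chelate with the C4 carbonyl, while the non-chelated 7-O-methyl ether is expected to survive.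

Compound list
1 | 2,6-dimethoxytoluene | COc1cccc(OC)c1C | starting material
2 | 2-(3,5-dimethoxy-4-methylphenyl)-4,4,5,5-tetramethyl-1,3,2-dioxaborolane | COc1cc(B2OC(C)(C)C(C)(C)O2)cc(OC)c1C | intermediate (not isolated)
3 | 3,5-dimethoxy-4-methylphenol | COc1cc(O)cc(OC)c1C | intermediate
4 | 1-(6-hydroxy-2,4-dimethoxy-3-methylphenyl)ethan-1-one | CC(=O)c1c(O)cc(OC)c(C)c1OC | intermediate
5 | 4-(benzyloxy)-3-bromobenzaldehyde | O=Cc1ccc(OCc2ccccc2)c(Br)c1 | starting material
6 | (E)-3-[4-(benzyloxy)-3-bromophenyl]-1-(6-hydroxy-2,4-dimethoxy-3-methylphenyl)prop-2-en-1-one | COc1cc(O)c(C(=O)/C=C/c2ccc(OCc3ccccc3)c(Br)c2)c(OC)c1C | intermediate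
7 | 2-[4-(benzyloxy)-3-bromophenyl]-5,7-dimethoxy-6-methyl-4H-chromen-4-one | COc1cc2oc(-c3ccc(OCc4ccccc4)c(Br)c3)cc(=O)c2c(OC)c1C | intermediate
8 | 2-[4-(benzyloxy)-3-(4,4,5,5-tetramethyl-1,3,2-dioxaborolan-2-yl)phenyl]-5,7-dimethoxy-6-methyl-4H-chromen-4-one | COc1cc2oc(-c3ccc(OCc4ccccc4)c(B4OC(C)(C)C(C)(C)O4)c3)cc(=O)c2c(OC)c1C | intermediate
9 | apigenin, 5,7-dihydroxy-2-(4-hydroxyphenyl)-4H-chromen-4-one | O=c1cc(-c2ccc(O)cc2)oc2cc(O)cc(O)c12 | starting material
10 | 5,7-bis(benzyloxy)-2-[4-(benzyloxy)phenyl]-4H-chromen-4-one | O=c1cc(-c2ccc(OCc3ccccc3)cc2)oc2cc(OCc3ccccc3)cc(OCc3ccccc3)c12 | intermediate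
11 | 5,7-bis(benzyloxy)-2-[4-(benzyloxy)phenyl]-8-iodo-4H-chromen-4-one | O=c1cc(-c2ccc(OCc3ccccc3)cc2)oc2c(I)c(OCc3ccccc3)cc(OCc3ccccc3)c12 | intermediate
12 | 5,7-bis(benzyloxy)-8-[2-(benzyloxy)-5-(5,7-dimethoxy-6-methyl-4-oxo-4H-chromen-2-yl)phenyl]-2-[4-(benzyloxy)phenyl]-4H-chromen-4-one | COc1cc2oc(-c3ccc(OCc4ccccc4)c(-c4c(OCc5ccccc5)cc(OCc5ccccc5)c5c(=O)cc(-c6ccc(OCc7ccccc7)cc6)oc45)c3)cc(=O)c2c(OC)c1C | intermediate
13 | 5,7-dihydroxy-8-[2-hydroxy-5-(5-hydroxy-7-methoxy-6-methyl-4-oxo-4H-chromen-2-yl)phenyl]-2-(4-hydroxyphenyl)-4H-chromen-4-one | COc1cc2oc(-c3ccc(O)c(-c4c(O)cc(O)c5c(=O)cc(-c6ccc(O)cc6)oc45)c3)cc(=O)c2c(O)c1C | target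

Total step count: 9. Longest linear sequence: 7 steps (steps 1, 2, 3, 4, 5, 8, 9).

Steps most likely to fail

Step 8. Transmetalation of the bulky, poorly soluble flavone boronate onto the hindered arylpalladium iodide may be slow, so that protodeboronation of 8 and reductive deiodination of 11 outrun the coupling. The fallback sets out from 5 and 11 and comes back at 12. Aldehyde 5 would be borylated (PdCl2(dppf), B2pin2, KOAc, dioxane) to 4-(benzyloxy)-3-(4,4,5,5-tetramethyl-1,3,2-dioxaborolan-2-yl)benzaldehyde F1, a small, soluble boronate that can be used in large excess. Suzuki coupling of F1 with 11 should give 4-(benzyloxy)-3-{5,7-bis(benzyloxy)-2-[4-(benzyloxy)phenyl]-4-oxo-4H-chromen-8-yl}benzaldehyde F2. Claisen–Schmidt condensation of F2 with ketone 4 (KOH or Ba(OH)2, EtOH/THF, rt) should give the (E)-chalcone F3, and I2/DMSO cyclisation of F3 would close the second pyranone to give 12.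

Step 7. Regiocontrol may be lost, with iodination at C6 beside C8 or double iodination of ring A. The fallback fixes the halogen before the pyranone exists. It does not set out from a numbered compound: purchased 1-(2,4,6-trihydroxyphenyl)ethan-1-one and 4-(benzyloxy)benzaldehyde take the place of compounds 9 and 10, and it comes back at 11. Selective dibenzylation of the two non-chelated hydroxyls (BnBr, K2CO3, acetone, reflux) should give 1-[2,4-bis(benzyloxy)-6-hydroxyphenyl]ethan-1-one F4. Iodination ortho to the free chelated phenol (benzyltrimethylammonium dichloroiodate, CaCO3, CH2Cl2/MeOH) should give 1-[4,6-bis(benzyloxy)-2-hydroxy-3-iodophenyl]ethan-1-one F5. Claisen–Schmidt condensation with 4-(benzyloxy)benzaldehyde (KOH, EtOH) should give (E)-1-[4,6-bis(benzyloxy)-2-hydroxy-3-iodophenyl]-3-[4-(benzyloxy)phenyl]prop-2-en-1-one F6. I2/DMSO cyclisation through the phenol next to the iodinated carbon would then place iodine at C8 and give 11.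

Step 9. The one-flask cleavage may be unbalanced: the chelated 5-O-methyl ether may be cleaved incompletely at temperatures where the benzyl ethers go, or longer exposure may start to attack the 7-O-methyl ether or benzylate the electron-rich rings. The fallback sets out from 12 and comes back at 13, separating the two events. Hydrogenolysis (H2, 10% Pd/C, THF/MeOH, rt) would remove the four benzyl ethers to give 5,7-dihydroxy-8-[2-hydroxy-5-(5,7-dimethoxy-6-methyl-4-oxo-4H-chromen-2-yl)phenyl]-2-(4-hydroxyphenyl)-4H-chromen-4-one F7. Chelation-controlled demethylation of the 5-O-methyl group alone (BCl3, CH2Cl2, 0 °C, or AlCl3 in MeCN) would then give 13.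

Further compounds
F1 | step 8 | 4-(benzyloxy)-3-(4,4,5,5-tetramethyl-1,3,2-dioxaborolan-2-yl)benzaldehyde | O=Cc1ccc(OCc2ccccc2)c(B2OC(C)(C)C(C)(C)O2)c1
F2 | step 8 | 4-(benzyloxy)-3-{5,7-bis(benzyloxy)-2-[4-(benzyloxy)phenyl]-4-oxo-4H-chromen-8-yl}benzaldehyde | O=Cc1ccc(OCc2ccccc2)c(-c2c(OCc3ccccc3)cc(OCc3ccccc3)c3c(=O)cc(-c4ccc(OCc5ccccc5)cc4)oc23)c1
F3 | step 8 | (E)-3-[4-(benzyloxy)-3-{5,7-bis(benzyloxy)-2-[4-(benzyloxy)phenyl]-4-oxo-4H-chromen-8-yl}phenyl]-1-(6-hydroxy-2,4-dimethoxy-3-methylphenyl)prop-2-en-1-one | COc1cc(O)c(C(=O)/C=C/c2ccc(OCc3ccccc3)c(-c3c(OCc4ccccc4)cc(OCc4ccccc4)c4c(=O)cc(-c5ccc(OCc6ccccc6)cc5)oc34)c2)c(OC)c1C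
F4 | step 7 | 1-[2,4-bis(benzyloxy)-6-hydroxyphenyl]ethan-1-one | CC(=O)c1c(O)cc(OCc2ccccc2)cc1OCc1ccccc1
F5 | step 7 | 1-[4,6-bis(benzyloxy)-2-hydroxy-3-iodophenyl]ethan-1-one | CC(=O)c1c(O)c(I)c(OCc2ccccc2)cc1OCc1ccccc1
F6 | step 7 | (E)-1-[4,6-bis(benzyloxy)-2-hydroxy-3-iodophenyl]-3-[4-(benzyloxy)phenyl]prop-2-en-1-one | O=C(/C=C/c1ccc(OCc2ccccc2)cc1)c1c(O)c(I)c(OCc2ccccc2)cc1OCc1ccccc1
F7 | step 9 | 5,7-dihydroxy-8-[2-hydroxy-5-(5,7-dimethoxy-6-methyl-4-oxo-4H-chromen-2-yl)phenyl]-2-(4-hydroxyphenyl)-4H-chromen-4-one | COc1cc2oc(-c3ccc(O)c(-c4c(O)cc(O)c5c(=O)cc(-c6ccc(O)cc6)oc45)c3)cc(=O)c2c(OC)c1C
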